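The route rests on disconnecting ring B at C5–C6 together with the C4–C19 bond. In one operation the C6 radical closes ring B onto C5 of a ring A enone, and the boron enolate so generated is hydroxymethylated at C4 by formaldehyde. The step exploits that C5, the ring-fusion CH, lies between the quaternary carbons C4 and C10 and that C4 is the α-carbon of a latent C3 ketone; C10 alone dictates the cis A/B fusion of the target. The precursor is an (S)-4-methylcyclohex-2-enone bearing a silyloxymethyl group on C4 and, on C10, a tether with ketal-masked C8 that ends in the C6 iodide.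

Key step: step 11

Numbering: labdane numbering throughout (ring A C1–C5 and C10; ring B C5–C10; C20 methyl on C10; C17 on C8; C18 and C19 on C4; C11–C12 and lactone C13–C16 on C9). "cis-Decalin" means the C5/C10-fused decahydronaphthalene with H-5 cis to C20. TES = triethylsilyl, TBS = tert-butyldimethylsilyl, DTBS = di-tert-butylsilanediyl bridging O18 and O19.

Assumption: the cinchona-derived primary amine of step 6 is taken to be the pseudoenantiomer that induces the S configuration at C10.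

Remark: the CIP descriptors at C9 and C10 change in 28 and 29 only because the C8 carbonyl alters priorities; the spatial arrangement is that of the target.

Step 1
Reactants: 1 3-chloropropanoyl chloride
Product: 2 3-chloro-N-methoxy-N-methylpropanamide
Conditions: MeNH(OMe)·HCl, K2CO3, CH2Cl2/H2O, 0 °C
Reagents that add atoms: N,O-dimethylhydroxylamine hydrochloride, CNOC.Cl
Why: Schotten–Baumann N-acylation; at 0 °C with a two-phase carbonate base the amine should be acylated faster than HCl is eliminated from the β-chloro amide.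

Step 2
Reactants: 2 3-chloro-N-methoxy-N-methylpropanamide; 3 2-methylallylmagnesium chloride
Product: 5 1-chloro-5-methylhex-5-en-3-one, via magnesium hemiaminal chelate 4 (not isolated)
Conditions: THF, −78 → −20 °C; cold aq. NH4Cl; used crude
Reagents that add atoms: none
Why: Weinreb ketone synthesis; the chelated tetrahedral adduct resists a second allylation, and cold near-neutral hydrolysis should release the ketone without alkene conjugation or loss of HCl.

Step 3
Reactants: 5 1-chloro-5-methylhex-5-en-3-one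
Product: 6 2-(2-chloroethyl)-2-(2-methylprop-2-en-1-yl)-1,3-dioxolane
Conditions: Me3SiOCH2CH2OSiMe3, Me3SiOTf (cat.), CH2Cl2, −78 → −20 °C; pyridine quench
Reagents that add atoms: 1,2-bis(trimethylsilyloxy)ethane, C[Si](C)(C)OCCO[Si](C)(C)C
Why: Silyl-transfer ketalisation at low temperature masks C8 without acid-induced migration of the methallyl double bond or elimination of chloride.

Step 4
Reactants: 6 2-(2-chloroethyl)-2-(2-methylprop-2-en-1-yl)-1,3-dioxolane
Product: 8 rac-3-[2-(2-chloroethyl)-1,3-dioxolan-2-yl]-2-methylpropan-1-ol, via B-alkyl-9-BBN 7 (not isolated)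
Conditions: 9-BBN, THF, 0 °C → rt; then NaOH (aq), H2O2, 0 °C
Reagents that add atoms: hydrogen peroxide, OO
Why: Anti-Markovnikov hydroboration–oxidation of the 1,1-disubstituted alkene; the methyl-bearing centre (later C10) forms racemic, which is irrelevant because it is set again in step 6.

Step 5
Reactants: 8 rac-3-[2-(2-chloroethyl)-1,3-dioxolan-2-yl]-2-methylpropan-1-ol
Product: 9 rac-3-[2-(2-chloroethyl)-1,3-dioxolan-2-yl]-2-methylpropanal
Conditions: Dess–Martin periodinane, NaHCO3, CH2Cl2, 0 °C → rt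
Reagents that add atoms: none
Why: Buffered Dess–Martin oxidation gives the α-methyl aldehyde without touching the ketal or the chloride.

Step 6
Reactants: 9 rac-3-[2-(2-chloroethyl)-1,3-dioxolan-2-yl]-2-methylpropanal; 10 methyl vinyl ketone
Product: 12 (4S)-4-{[2-(2-chloroethyl)-1,3-dioxolan-2-yl]methyl}-4-methylcyclohex-2-en-1-one, via keto aldehyde 11 (not isolated)
Conditions: 9-amino-9-deoxy-epi-quinidine or 9-amino-9-deoxy-epi-quinine (20 mol %, with the pseudoenantiomer chosen for (S)-12), PhCO2H (40 mol %), toluene, 0 °C → rt; then KOH (cat.), MeOH, rt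
Reagents that add atoms: none
Why: Amine-catalysed asymmetric Robinson annulation (Michael addition, then intramolecular aldol condensation); the racemic aldehyde converges on one trisubstituted enamine whose geometry is biased by the bulky ketal arm against methyl, and its open face adds to the enone to set quaternary C10 as S.

Step 7
Reactants: 12 (4S)-4-{[2-(2-chloroethyl)-1,3-dioxolan-2-yl]methyl}-4-methylcyclohex-2-en-1-one
Product: 13 (4S)-4-{[2-(2-chloroethyl)-1,3-dioxolan-2-yl]methyl}-2-iodo-4-methylcyclohex-2-en-1-one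
Conditions: I2, K2CO3, DMAP (cat.), THF/H2O, rt
Reagents that add atoms: iodine, II
Why: α-Iodination of the enone by a Morita–Baylis–Hillman-type addition–iodination–elimination sequence, which tolerates the quaternary γ-carbon.

Step 8
Reactants: 13 (4S)-4-{[2-(2-chloroethyl)-1,3-dioxolan-2-yl]methyl}-2-iodo-4-methylcyclohex-2-en-1-one
Product: 14 (4S)-4-{[2-(2-chloroethyl)-1,3-dioxolan-2-yl]methyl}-2-(hydroxymethyl)-4-methylcyclohex-2-en-1-one
Conditions: Bu3SnCH2OH, Pd(PPh3)4, 1,4-dioxane, 90 °C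
Reagents that add atoms: (tributylstannyl)methanol, CCCC[Sn](CCCC)(CCCC)CO
Why: Stille coupling of the α-iodoenone installs C18 with its oxygen; the primary alkyl chloride should not undergo oxidative addition to zerovalent palladium under these conditions.

Step 9
Reactants: 14 (4S)-4-{[2-(2-chloroethyl)-1,3-dioxolan-2-yl]methyl}-2-(hydroxymethyl)-4-methylcyclohex-2-en-1-one
Product: 15 (4S)-2-(hydroxymethyl)-4-{[2-(2-iodoethyl)-1,3-dioxolan-2-yl]methyl}-4-methylcyclohex-2-en-1-one
Conditions: NaI, NaHCO3, butan-2-one, 75 °C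
Reagents that add atoms: sodium iodide, [Na+].[I-]
Why: Finkelstein exchange (SN2) at the unhindered primary chloride, driven by precipitation of NaCl.

Step 10
Reactants: 15 (4S)-2-(hydroxymethyl)-4-{[2-(2-iodoethyl)-1,3-dioxolan-2-yl]methyl}-4-methylcyclohex-2-en-1-one
Product: 16 (4S)-4-{[2-(2-iodoethyl)-1,3-dioxolan-2-yl]methyl}-4-methyl-2-{[(triethylsilyl)oxy]methyl}cyclohex-2-en-1-one
Conditions: Et3SiCl, imidazole, DMAP (cat.), CH2Cl2, 0 °C
Reagents that add atoms: chlorotriethylsilane, CC[Si](Cl)(CC)CC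
Why: Silylation of the primary allylic alcohol; the TES ether survives chromatography and the aprotic radical step, yet is cleaved in the work-up of step 11.

Step 11
Reactants: 16 (4S)-4-{[2-(2-iodoethyl)-1,3-dioxolan-2-yl]methyl}-4-methyl-2-{[(triethylsilyl)oxy]methyl}cyclohex-2-en-1-one; 17 formaldehyde
Product: 20 (5R,10S)-4,4-bis(hydroxymethyl)-10-methyl-cis-decalin-3,8-dione 8-(ethylene ketal), via diethylboron enolate 18 (not isolated), via mono-TES aldol 19 (not isolated)
Conditions: Et3B (3 equiv), air (slow addition), CH2Cl2, −40 → 0 °C; then anhydrous monomeric CH2O in THF, −78 → −20 °C; pH 7 buffer; then HF·pyridine, pyridine, THF, 0 °C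
Reagents that add atoms: none
Why: Ethyl radicals from Et3B/O2 abstract iodine from C6, the primary C6 radical adds to C5 (the β-carbon of the ring A enone), and the C4 enoxyl radical is captured at oxygen by Et3B, which releases the chain-carrying ethyl radical and gives a C3–O–BEt2 enolate that then adds to formaldehyde at C4. The closest known reaction type is the triethylborane-mediated radical conjugate addition–boron enolate aldol sequence (radical–polar crossover), here with the radical event made intramolecular. Ring B closes in the 6-exo-trig mode; 7-endo attack at C4 is disfavoured because only attack at C5 gives the delocalised enoxyl radical. The new stereocentre C5 is controlled by C10: the tether from C10 can reach the adjacent C5 only on its own face, so C6 and C9 become cis and H-5 ends up cis to the C20 methyl (5R from 10S). The step needs aldol addition to outrun protonation of the enolate and β-elimination of the O18 silyloxide, which the aprotic medium, the silyl cap, the low temperature and the high electrophilicity of monomeric formaldehyde should secure; C4 needs no facial control because both arms become identical on desilylation.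

Step 12
Reactants: 20 (5R,10S)-4,4-bis(hydroxymethyl)-10-methyl-cis-decalin-3,8-dione 8-(ethylene ketal)
Product: 21 (5R,10S)-18,19-O-DTBS-4,4-bis(oxymethyl)-10-methyl-cis-decalin-3,8-dione 8-(ethylene ketal)
Conditions: t-Bu2Si(OTf)2, 2,6-lutidine, CH2Cl2, 0 °C
Reagents that add atoms: di-tert-butylsilyl bis(trifluoromethanesulfonate), CC(C)(C)[Si](OS(=O)(=O)C(F)(F)F)(OS(=O)(=O)C(F)(F)F)C(C)(C)C
Why: Cyclic silylene formation on the 1,3-diol protects both arms in one operation with a group that should survive dissolving metal, mild aqueous acid, enolate and hydride chemistry.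

Step 13
Reactants: 21 (5R,10S)-18,19-O-DTBS-4,4-bis(oxymethyl)-10-methyl-cis-decalin-3,8-dione 8-(ethylene ketal)
Product: 22 (3R,5R,10S)-3-hydroxy-18,19-O-DTBS-4,4-bis(oxymethyl)-10-methyl-cis-decalin-8-one ethylene ketal
Conditions: Li, NH3(l)/THF, t-BuOH, −78 °C; NH4Cl
Reagents that add atoms: none
Why: Dissolving-metal (Birch-type) ketone reduction, which gives the thermodynamically favoured alcohol; the geminally substituted C4 holds the cis-decalin in the conformer with C20 axial on ring A, where the C3–OH cis to C20 is equatorial and its epimer would be syn-diaxial to C6, so C3 should be set as R.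

Step 14
Reactants: 22 (3R,5R,10S)-3-hydroxy-18,19-O-DTBS-4,4-bis(oxymethyl)-10-methyl-cis-decalin-8-one ethylene ketal
Product: 23 (3R,5R,10S)-3-(TBSO)-18,19-O-DTBS-4,4-bis(oxymethyl)-10-methyl-cis-decalin-8-one ethylene ketal
Conditions: TBSOTf, 2,6-lutidine, CH2Cl2, 0 °C → rt
Reagents that add atoms: tert-butyldimethylsilyl trifluoromethanesulfonate, CC(C)(C)[Si](C)(C)OS(=O)(=O)C(F)(F)F
Why: Silylation of the hindered neopentylic secondary alcohol with the reactive silyl triflate; the ketal is inert to the lutidine-buffered reagent.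

Step 15
Reactants: 23 (3R,5R,10S)-3-(TBSO)-18,19-O-DTBS-4,4-bis(oxymethyl)-10-methyl-cis-decalin-8-one ethylene ketal
Product: 24 (3R,5R,10S)-3-(TBSO)-18,19-O-DTBS-4,4-bis(oxymethyl)-10-methyl-cis-decalin-8-one
Conditions: PPTS, acetone/H2O, 55 °C
Reagents that add atoms: water, O
Why: Acid-catalysed ketal hydrolysis (exchange into acetone) unmasks C8; both hindered silyl groups should be stable to the pyridinium salt.

Step 16
Reactants: 24 (3R,5R,10S)-3-(TBSO)-18,19-O-DTBS-4,4-bis(oxymethyl)-10-methyl-cis-decalin-8-one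
Product: 25 (3R,5R,10S)-3-(TBSO)-18,19-O-DTBS-4,4-bis(oxymethyl)-10-methyl-cis-decal-6-en-8-one
Conditions: IBX, DMSO/toluene, 70 °C
Reagents that add atoms: none
Why: IBX-mediated α,β-dehydrogenation of the ketone; only C6–C7 can be desaturated because C10 is quaternary, so the enone forms regioselectively and removes C7 as an enolisable site.

Step 17
Reactants: 25 (3R,5R,10S)-3-(TBSO)-18,19-O-DTBS-4,4-bis(oxymethyl)-10-methyl-cis-decal-6-en-8-one; 26 ethyl iodoacetate
Product: 28 ethyl [(3R,5R,9S,10R)-3-(TBSO)-18,19-O-DTBS-4,4-bis(oxymethyl)-10-methyl-8-oxo-cis-decal-6-en-9-yl]acetate, via lithium dienolate 27 (not isolated)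
Conditions: LiN(i-Pr)2, THF, −78 °C; then 26, DMPU, −78 → −40 °C
Reagents that add atoms: none
Why: Kinetic α′-deprotonation at C9 and SN2 alkylation of the cross-conjugated lithium dienolate with the activated iodide; ring A shields the concave face of the cis-fused bicycle in either ring conformer, so the electrophile should enter C9 anti to the C1–C10 bond and place the chain cis to the C20 methyl.

Step 18
Reactants: 28 ethyl [(3R,5R,9S,10R)-3-(TBSO)-18,19-O-DTBS-4,4-bis(oxymethyl)-10-methyl-8-oxo-cis-decal-6-en-9-yl]acetate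
Product: 29 ethyl [(3R,5R,9S,10R)-3-(TBSO)-18,19-O-DTBS-4,4-bis(oxymethyl)-10-methyl-8-oxo-cis-decalin-9-yl]acetate
Conditions: H2 (1 atm), Pd/C, EtOAc, rt
Reagents that add atoms: none
Why: Heterogeneous catalytic hydrogenation saturates the C6=C7 bond under neutral conditions that should not epimerise C9.

Step 19
Reactants: 29 ethyl [(3R,5R,9S,10R)-3-(TBSO)-18,19-O-DTBS-4,4-bis(oxymethyl)-10-methyl-8-oxo-cis-decalin-9-yl]acetate
Product: 30 ethyl [(3R,5R,9R,10S)-3-(TBSO)-18,19-O-DTBS-4,4-bis(oxymethyl)-10-methyl-8-methylidene-cis-decalin-9-yl]acetate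
Conditions: Zn, CH2Br2, TiCl4, THF (preformed reagent); then 29, CH2Cl2, 0 °C → rt
Reagents that add atoms: dibromomethane, BrCBr
Why: Takai–Lombardo methylenation; the non-basic zinc–titanium methylene reagent converts the hindered, epimerisable ketone into the C8=C17 alkene without enolisation and leaves the ester untouched.

Step 20
Reactants: 30 ethyl [(3R,5R,9R,10S)-3-(TBSO)-18,19-O-DTBS-4,4-bis(oxymethyl)-10-methyl-8-methylidene-cis-decalin-9-yl]acetate
Product: 31 2-[(3R,5R,9R,10S)-3-(TBSO)-18,19-O-DTBS-4,4-bis(oxymethyl)-10-methyl-8-methylidene-cis-decalin-9-yl]ethan-1-ol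
Conditions: (i-Bu)2AlH, CH2Cl2, −78 → 0 °C; aq. KNaC4H4O6
Reagents that add atoms: none
Why: Hydride reduction of the ester to the primary alcohol (C12); silyl ethers and the isolated alkene are inert.

Step 21
Reactants: 31 2-[(3R,5R,9R,10S)-3-(TBSO)-18,19-O-DTBS-4,4-bis(oxymethyl)-10-methyl-8-methylidene-cis-decalin-9-yl]ethan-1-ol
Product: 32 (3R,5R,9R,10S)-9-(2-iodoethyl)-3-(TBSO)-18,19-O-DTBS-4,4-bis(oxymethyl)-10-methyl-8-methylidene-cis-decalin
Conditions: I2, PPh3, imidazole, CH2Cl2, 0 °C → rt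
Reagents that add atoms: iodine, II
Why: Appel-type iodination of the primary alcohol through its alkoxyphosphonium salt (SN2 at CH2).

Step 22
Reactants: 33 3-bromooxolan-2-one
Product: 34 3-(phenylsulfanyl)oxolan-2-one
Conditions: PhSH, Et3N, CH2Cl2, 0 °C → rt
Reagents that add atoms: thiophenol, Sc1ccccc1
Why: SN2 displacement of the activated α-bromide by thiolate.

Step 23
Reactants: 32 (3R,5R,9R,10S)-9-(2-iodoethyl)-3-(TBSO)-18,19-O-DTBS-4,4-bis(oxymethyl)-10-methyl-8-methylidene-cis-decalin; 34 3-(phenylsulfanyl)oxolan-2-one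
Product: 36 3-{2-[(3R,5R,9R,10S)-3-(TBSO)-18,19-O-DTBS-4,4-bis(oxymethyl)-10-methyl-8-methylidene-cis-decalin-9-yl]ethyl}-3-(phenylsulfanyl)oxolan-2-one (C13 epimers), via potassium enolate 35 (not isolated)
Conditions: 34, KN(SiMe3)2, THF, 0 °C; then 32, DMPU, 0 °C → rt
Reagents that add atoms: none
Why: SN2 alkylation of the sulfur-stabilised lactone enolate with the unhindered primary iodide forms C12–C13; the C13 centre forms as a mixture that is erased in step 24.

Step 24
Reactants: 36 3-{2-[(3R,5R,9R,10S)-3-(TBSO)-18,19-O-DTBS-4,4-bis(oxymethyl)-10-methyl-8-methylidene-cis-decalin-9-yl]ethyl}-3-(phenylsulfanyl)oxolan-2-one (C13 epimers)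
Product: 38 3-{2-[(3R,5R,9R,10S)-3-(TBSO)-18,19-O-DTBS-4,4-bis(oxymethyl)-10-methyl-8-methylidene-cis-decalin-9-yl]ethyl}furan-2(5H)-one, via sulfoxide 37 (not isolated)
Conditions: m-CPBA (1 equiv), NaHCO3, CH2Cl2, −78 → −30 °C; work-up; then toluene, 110 °C
Reagents that add atoms: none
Why: Chemoselective S-oxidation (the sulfide is far more nucleophilic than the 1,1-disubstituted alkene) followed by thermal sulfoxide syn-elimination toward the ring CH2, which gives the endocyclic C13=C14 butenolide.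

Step 25
Reactants: 38 3-{2-[(3R,5R,9R,10S)-3-(TBSO)-18,19-O-DTBS-4,4-bis(oxymethyl)-10-methyl-8-methylidene-cis-decalin-9-yl]ethyl}furan-2(5H)-one
Product: 39 (3R,5R,9R,10S)-3,18,19-trihydroxylabda-8(17),13-dien-16,15-olide (CNP0146463.1)
Conditions: HF·pyridine, pyridine, THF, 0 °C → rt
Reagents that add atoms: none
Why: Fluoride-mediated cleavage of the silylene and the silyl ether under buffered, weakly acidic conditions that should spare the butenolide and the exocyclic alkene.

Compound list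
1 | 3-chloropropanoyl chloride | O=C(Cl)CCCl | starting material
2 | 3-chloro-N-methoxy-N-methylpropanamide | CON(C)C(=O)CCCl | intermediate
3 | 2-methylallylmagnesium chloride | CC(=C)C[Mg]Cl | starting material
4 | magnesium hemiaminal chelate (tetrahedral adduct of 2 and 3) | CON(C)C(CCCl)(CC(C)=C)O[Mg]Cl | intermediate
5 | 1-chloro-5-methylhex-5-en-3-one | CC(=C)CC(=O)CCCl | intermediate
6 | 2-(2-chloroethyl)-2-(2-methylprop-2-en-1-yl)-1,3-dioxolane | CC(=C)CC1(CCCl)OCCO1 | intermediate
7 | B-alkyl-9-borabicyclo[3.3.1]nonane from 6 | CC(CB1C2CCCC1CCC2)CC1(CCCl)OCCO1 | intermediate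
8 | rac-3-[2-(2-chloroethyl)-1,3-dioxolan-2-yl]-2-methylpropan-1-ol | CC(CO)CC1(CCCl)OCCO1 | intermediate
9 | rac-3-[2-(2-chloroethyl)-1,3-dioxolan-2-yl]-2-methylpropanal | CC(C=O)CC1(CCCl)OCCO1 | intermediate
10 | methyl vinyl ketone | CC(=O)C=C | starting material
11 | (2S)-2-{[2-(2-chloroethyl)-1,3-dioxolan-2-yl]methyl}-2-methyl-5-oxohexanal | CC(=O)CC[C@@](C)(CC1(CCCl)OCCO1)C=O | intermediate
12 | (4S)-4-{[2-(2-chloroethyl)-1,3-dioxolan-2-yl]methyl}-4-methylcyclohex-2-en-1-one | O=C1CC[C@@](C)(CC2(CCCl)OCCO2)C=C1 | intermediate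
13 | (4S)-4-{[2-(2-chloroethyl)-1,3-dioxolan-2-yl]methyl}-2-iodo-4-methylcyclohex-2-en-1-one | O=C1CC[C@@](C)(CC2(CCCl)OCCO2)C=C1I | intermediate
14 | (4S)-4-{[2-(2-chloroethyl)-1,3-dioxolan-2-yl]methyl}-2-(hydroxymethyl)-4-methylcyclohex-2-en-1-one | O=C1CC[C@@](C)(CC2(CCCl)OCCO2)C=C1CO | intermediate
15 | (4S)-2-(hydroxymethyl)-4-{[2-(2-iodoethyl)-1,3-dioxolan-2-yl]methyl}-4-methylcyclohex-2-en-1-one | O=C1CC[C@@](C)(CC2(CCI)OCCO2)C=C1CO | intermediate
16 | (4S)-4-{[2-(2-iodoethyl)-1,3-dioxolan-2-yl]methyl}-4-methyl-2-{[(triethylsilyl)oxy]methyl}cyclohex-2-en-1-one | O=C1CC[C@@](C)(CC2(CCI)OCCO2)C=C1CO[Si](CC)(CC)CC | intermediate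
17 | formaldehyde | C=O | starting material
18 | diethylboron enolate of the cyclised ketone (C3–OBEt2, C3=C4, O18–TES, C8 ethylene ketal) | O1CCOC12CC[C@H]3C(CO[Si](CC)(CC)CC)=C(OB(CC)CC)CC[C@@]3(C)C2 | intermediate
19 | 18-O-TES ether of 20 (C4 epimers) | O1CCOC12CC[C@H]3C(CO)(CO[Si](CC)(CC)CC)C(=O)CC[C@@]3(C)C2 | intermediate
20 | (5R,10S)-4,4-bis(hydroxymethyl)-10-methyl-cis-decalin-3,8-dione 8-(ethylene ketal) | O1CCOC12CC[C@H]3C(CO)(CO)C(=O)CC[C@@]3(C)C2 | intermediate
21 | (5R,10S)-18,19-O-DTBS-4,4-bis(oxymethyl)-10-methyl-cis-decalin-3,8-dione 8-(ethylene ketal) | O1CCOC12CC[C@H]3C4(CO[Si](C(C)(C)C)(C(C)(C)C)OC4)C(=O)CC[C@@]3(C)C2 | intermediate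
22 | (3R,5R,10S)-3-hydroxy-18,19-O-DTBS-4,4-bis(oxymethyl)-10-methyl-cis-decalin-8-one ethylene ketal | O1CCOC12CC[C@H]3C4(CO[Si](C(C)(C)C)(C(C)(C)C)OC4)[C@H](O)CC[C@@]3(C)C2 | intermediate
23 | (3R,5R,10S)-3-(TBSO)-18,19-O-DTBS-4,4-bis(oxymethyl)-10-methyl-cis-decalin-8-one ethylene ketal | O1CCOC12CC[C@H]3C4(CO[Si](C(C)(C)C)(C(C)(C)C)OC4)[C@H](O[Si](C)(C)C(C)(C)C)CC[C@@]3(C)C2 | intermediate
24 | (3R,5R,10S)-3-(TBSO)-18,19-O-DTBS-4,4-bis(oxymethyl)-10-methyl-cis-decalin-8-one | O=C1CC[C@H]2C3(CO[Si](C(C)(C)C)(C(C)(C)C)OC3)[C@H](O[Si](C)(C)C(C)(C)C)CC[C@@]2(C)C1 | intermediate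
25 | (3R,5R,10S)-3-(TBSO)-18,19-O-DTBS-4,4-bis(oxymethyl)-10-methyl-cis-decal-6-en-8-one | O=C1C=C[C@H]2C3(CO[Si](C(C)(C)C)(C(C)(C)C)OC3)[C@H](O[Si](C)(C)C(C)(C)C)CC[C@@]2(C)C1 | intermediate
26 | ethyl iodoacetate | CCOC(=O)CI | starting material
27 | lithium dienolate of 25 (C8–OLi, C8=C9, C6=C7) | [Li]OC=1C=C[C@H]2C3(CO[Si](C(C)(C)C)(C(C)(C)C)OC3)[C@H](O[Si](C)(C)C(C)(C)C)CC[C@@]2(C)C=1 | intermediate
28 | ethyl [(3R,5R,9S,10R)-3-(TBSO)-18,19-O-DTBS-4,4-bis(oxymethyl)-10-methyl-8-oxo-cis-decal-6-en-9-yl]acetate | O=C1C=C[C@H]2C3(CO[Si](C(C)(C)C)(C(C)(C)C)OC3)[C@H](O[Si](C)(C)C(C)(C)C)CC[C@@]2(C)[C@@H]1CC(=O)OCC | intermediate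
29 | ethyl [(3R,5R,9S,10R)-3-(TBSO)-18,19-O-DTBS-4,4-bis(oxymethyl)-10-methyl-8-oxo-cis-decalin-9-yl]acetate | O=C1CC[C@H]2C3(CO[Si](C(C)(C)C)(C(C)(C)C)OC3)[C@H](O[Si](C)(C)C(C)(C)C)CC[C@@]2(C)[C@@H]1CC(=O)OCC | intermediate
30 | ethyl [(3R,5R,9R,10S)-3-(TBSO)-18,19-O-DTBS-4,4-bis(oxymethyl)-10-methyl-8-methylidene-cis-decalin-9-yl]acetate | C=C1CC[C@H]2C3(CO[Si](C(C)(C)C)(C(C)(C)C)OC3)[C@H](O[Si](C)(C)C(C)(C)C)CC[C@@]2(C)[C@@H]1CC(=O)OCC | intermediate
31 | 2-[(3R,5R,9R,10S)-3-(TBSO)-18,19-O-DTBS-4,4-bis(oxymethyl)-10-methyl-8-methylidene-cis-decalin-9-yl]ethan-1-ol | C=C1CC[C@H]2C3(CO[Si](C(C)(C)C)(C(C)(C)C)OC3)[C@H](O[Si](C)(C)C(C)(C)C)CC[C@@]2(C)[C@@H]1CCO | intermediate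
32 | (3R,5R,9R,10S)-9-(2-iodoethyl)-3-(TBSO)-18,19-O-DTBS-4,4-bis(oxymethyl)-10-methyl-8-methylidene-cis-decalin | C=C1CC[C@H]2C3(CO[Si](C(C)(C)C)(C(C)(C)C)OC3)[C@H](O[Si](C)(C)C(C)(C)C)CC[C@@]2(C)[C@@H]1CCI | intermediate
33 | 3-bromooxolan-2-one (α-bromo-γ-butyrolactone, racemic) | BrC1CCOC1=O | starting material
34 | 3-(phenylsulfanyl)oxolan-2-one (racemic) | O=C1OCCC1Sc1ccccc1 | intermediate
35 | potassium enolate of 34 | [K]OC1=C(Sc2ccccc2)CCO1 | intermediate
36 | 3-{2-[(3R,5R,9R,10S)-3-(TBSO)-18,19-O-DTBS-4,4-bis(oxymethyl)-10-methyl-8-methylidene-cis-decalin-9-yl]ethyl}-3-(phenylsulfanyl)oxolan-2-one (C13 epimers) | C=C1CC[C@H]2C3(CO[Si](C(C)(C)C)(C(C)(C)C)OC3)[C@H](O[Si](C)(C)C(C)(C)C)CC[C@@]2(C)[C@@H]1CCC1(Sc2ccccc2)CCOC1=O | intermediate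
37 | S-oxide of 36 (sulfoxide, epimer mixture) | C=C1CC[C@H]2C3(CO[Si](C(C)(C)C)(C(C)(C)C)OC3)[C@H](O[Si](C)(C)C(C)(C)C)CC[C@@]2(C)[C@@H]1CCC1(S(=O)c2ccccc2)CCOC1=O | intermediate
38 | 3-{2-[(3R,5R,9R,10S)-3-(TBSO)-18,19-O-DTBS-4,4-bis(oxymethyl)-10-methyl-8-methylidene-cis-decalin-9-yl]ethyl}furan-2(5H)-one | C=C1CC[C@H]2C3(CO[Si](C(C)(C)C)(C(C)(C)C)OC3)[C@H](O[Si](C)(C)C(C)(C)C)CC[C@@]2(C)[C@@H]1CCC1=CCOC1=O | intermediate
39 | (3R,5R,9R,10S)-3,18,19-trihydroxylabda-8(17),13-dien-16,15-olide (CNP0146463.1) | C=C1CC[C@H]2C(CO)(CO)[C@H](O)CC[C@@]2(C)[C@@H]1CCC1=CCOC1=O | target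

Total step count: 25. Longest linear sequence: 24 (steps 1–21 and 23–25; step 22 is a one-step branch).

Steps most likely to fail

Step 11. The tandem would break if the boron enolate is protonated or loses the O18 silyloxide before it meets formaldehyde, or if the C6 radical is quenched by hydrogen abstraction before ring closure. Fallback: the radical and the polar event are separated. Setting out from 16, a reductive Giese-type cyclisation with (Me3Si)3SiH and AIBN in toluene at 80 °C should give, under the same C10 control, the cis-fused C4–H ketone F1. Equilibrating silylation (Me3SiCl, NaI, Et3N, MeCN) should then give the tetrasubstituted trimethylsilyl enol ether F2. A Mukaiyama-type hydroxymethylation with aqueous formaldehyde and Yb(OTf)3 in THF should deliver 19, which HF·pyridine converts into 20, where the route is rejoined.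

Step 6. Incomplete control of the enamine geometry of the α-methyl aldehyde would erode the enantiofacial discrimination at C10. Fallback: asymmetric catalysis is replaced by resolution. From 9 and 10, a pyrrolidine-mediated Stork enamine Michael addition followed by KOH/MeOH aldol condensation gives the racemic enone F3. Preparative chromatography on an amylose tris(3,5-dimethylphenylcarbamate) stationary phase then supplies the S enantiomer, which is 12.

Step 17. The electrophile may attack the ring A face of the C9 dienolate, or γ-deprotonation at C5 may compete with the slow reaction at the neopentyl C9.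

Further compounds
F1 | step 11 | cis-fused C4–H ketone: (5S,10S)-4-[(triethylsilyloxy)methyl]-10-methyl-cis-decalin-3,8-dione 8-(ethylene ketal), C4 epimers | O1CCOC12CC[C@H]3C(CO[Si](CC)(CC)CC)C(=O)CC[C@@]3(C)C2
F2 | step 11 | trimethylsilyl enol ether of F1 (C3–OSiMe3, C3=C4) | O1CCOC12CC[C@H]3C(CO[Si](CC)(CC)CC)=C(O[Si](C)(C)C)CC[C@@]3(C)C2
F3 | step 6 | racemic 4-{[2-(2-chloroethyl)-1,3-dioxolan-2-yl]methyl}-4-methylcyclohex-2-en-1-one | O=C1CCC(C)(CC2(CCCl)OCCO2)C=C1
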